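Ring B, the outer benzo ring of the dioxin, is disconnected to squaric acid. The four contiguous ring B carbons that carry the free hydroxyl, the ring A ether oxygen, the ring C ether oxygen and the second dioxin oxygen are the squarate carbons; the C(OH)–CH pair comes from methyl vinyl ether. The key step exploits this run of five oxygen-bearing ring B carbons. Heating a 4-hydroxy-4-(1-methoxyvinyl)cyclobutenone that bears the ring A aryloxy group at C2 and the 1-bromodibenzofuran-2-yloxy group (rings C, D and E) at C3 opens the four-membered ring and recloses it to the penta-oxygenated ring B hydroquinone in one operation, forming the ring and one C–C bond.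

Key step: step 13

Assumption: 2-fluoro-4,6-dimethoxybenzaldehyde and (3,5-dimethoxyphenyl)boronic acid are taken as catalogue compounds; the carbinol carbon of the cyclobutenone, absent from the achiral target, is carried as a racemate and is erased on aromatisation.

Ring letters: A = 3,5-dihydroxyphenoxy group on ring B; B = outer benzo ring of the dioxin; C = central ring shared by dioxin and furan; D = outer benzo ring of the furan; E = 3,5-dihydroxyphenoxy group on ring D.

Step 1
Reactants: 1 5-bromovanillin (3-bromo-4-hydroxy-5-methoxybenzaldehyde)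
Product: 2 3-bromo-4-hydroxy-2-iodo-5-methoxybenzaldehyde
Conditions: NIS, CF3CO2H, TfOH (cat.), 0 °C → rt, dark
Reagents that add atoms: N-iodosuccinimide, O=C1CCC(=O)N1I
Why: Electrophilic aromatic iodination: the positions ortho and para to the hydroxyl are blocked, so the methoxy group should direct iodine para to itself, to the carbon between the formyl group and bromine, the site that a second bromine is known to enter in this aldehyde.

Step 2
Reactants: 2 3-bromo-4-hydroxy-2-iodo-5-methoxybenzaldehyde
Product: 3 4-(benzyloxy)-3-bromo-2-iodo-5-methoxybenzaldehyde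
Conditions: BnBr, K2CO3, DMF, 50 °C
Reagents that add atoms: benzyl bromide, BrCc1ccccc1
Why: Williamson etherification (SN2) of the acidic phenoxide masks the future ring C phenol as a benzyl ether that tolerates peracid, carbonate bases, palladium and copper and can later be removed without touching methyl ethers or the aryl bromide.

Step 3
Reactants: 3 4-(benzyloxy)-3-bromo-2-iodo-5-methoxybenzaldehyde
Product: 5 4-(benzyloxy)-3-bromo-2-iodo-5-methoxyphenol, via aryl formate 4 (not isolated)
Conditions: mCPBA, CH2Cl2, 0 °C → rt; then K2CO3, MeOH, rt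
Reagents that add atoms: 3-chloroperoxybenzoic acid, OOC(=O)c1cccc(Cl)c1
Why: Baeyer–Villiger oxidation of an alkoxy-substituted benzaldehyde: the electron-rich, ortho-substituted aryl group should migrate in the Criegee intermediate to give the formate, which mild methanolysis cleaves to the phenol that becomes the furan oxygen.

Step 4
Reactants: 5 4-(benzyloxy)-3-bromo-2-iodo-5-methoxyphenol; 6 2-fluoro-4,6-dimethoxybenzaldehyde
Product: 7 2-[4-(benzyloxy)-3-bromo-2-iodo-5-methoxyphenoxy]-4,6-dimethoxybenzaldehyde
Conditions: Cs2CO3, DMSO, 110 °C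
Reagents that add atoms: none
Why: Nucleophilic aromatic substitution (SNAr, addition–elimination): the phenoxide displaces fluoride activated by the ortho formyl group, a metal-free diaryl ether synthesis that leaves the C–I and C–Br bonds of ring C untouched.

Step 5
Reactants: 7 2-[4-(benzyloxy)-3-bromo-2-iodo-5-methoxyphenoxy]-4,6-dimethoxybenzaldehyde
Product: 8 8-(benzyloxy)-9-bromo-1,3,7-trimethoxydibenzo[b,d]furan-4-carbaldehyde (formyl group next to the furan oxygen on ring D; bromine in the bay position of ring C)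
Conditions: Pd(OAc)2 (10 mol %), PPh3 (20 mol %), Ag2CO3, DMA, 100 °C
Reagents that add atoms: none
Why: Palladium-catalysed intramolecular direct arylation (concerted metalation–deprotonation): zerovalent palladium should insert into the C–I bond much faster than into the flanked C–Br bond, and the aldehyde ring offers only one C–H ortho to the ether oxygen, so a single dibenzofuran can form.

Step 6
Reactants: 8 8-(benzyloxy)-9-bromo-1,3,7-trimethoxydibenzo[b,d]furan-4-carbaldehyde
Product: 10 8-(benzyloxy)-9-bromo-1,3,7-trimethoxydibenzo[b,d]furan-4-ol, via dibenzofuranyl formate 9 (not isolated)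
Conditions: mCPBA, CH2Cl2, 0 °C; then K2CO3, MeOH, rt
Reagents that add atoms: 3-chloroperoxybenzoic acid, OOC(=O)c1cccc(Cl)c1
Why: Baeyer–Villiger oxidation: the 2,4,6-trioxygenated aryl group migrates readily, and methanolysis of the formate unmasks the ring D phenol between the furan oxygen and a methoxy group.

Step 7
Reactants: 10 8-(benzyloxy)-9-bromo-1,3,7-trimethoxydibenzo[b,d]furan-4-ol; 11 (3,5-dimethoxyphenyl)boronic acid
Product: 12 2-(benzyloxy)-1-bromo-6-(3,5-dimethoxyphenoxy)-3,7,9-trimethoxydibenzo[b,d]furan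
Conditions: Cu(OAc)2, pyridine, 4 Å MS, CH2Cl2, O2 (1 atm), rt
Reagents that add atoms: none
Why: Chan–Lam oxidative coupling of a phenol with an arylboronic acid on divalent copper runs at room temperature and does not insert into the aryl bromide, so the ring D–O–ring E ether is made without loss of the bay C–Br bond.

Step 8
Reactants: 12 2-(benzyloxy)-1-bromo-6-(3,5-dimethoxyphenoxy)-3,7,9-trimethoxydibenzo[b,d]furan
Product: 13 1-bromo-6-(3,5-dimethoxyphenoxy)-3,7,9-trimethoxydibenzo[b,d]furan-2-ol
Conditions: BCl3, C6HMe5, CH2Cl2, −78 °C; MeOH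
Reagents that add atoms: none
Why: Lewis-acid debenzylation: BCl3 ionises the benzyl ether at −78 °C, pentamethylbenzene traps the benzyl cation before it can alkylate the electron-rich rings, and methyl ethers and the aryl bromide are inert at this temperature.

Step 9
Reactants: 14 squaric acid
Product: 15 3,4-dichlorocyclobut-3-ene-1,2-dione
Conditions: (COCl)2, DMF (cat.), CH2Cl2, reflux
Reagents that add atoms: oxalyl chloride, ClC(=O)C(Cl)=O
Why: Chlorodehydroxylation of the vinylogous acid by the Vilsmeier-type chloroiminium species formed from oxalyl chloride and DMF gives the vinylogous acid chloride.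

Step 10
Reactants: 15 3,4-dichlorocyclobut-3-ene-1,2-dione; 16 3,5-dimethoxyphenol
Product: 17 3-chloro-4-(3,5-dimethoxyphenoxy)cyclobut-3-ene-1,2-dione
Conditions: 16 (1.0 equiv, slow addition), i-Pr2NEt, CH2Cl2, −78 → 0 °C; used crude
Reagents that add atoms: none
Why: Addition–elimination at a vinylogous acid chloride: substitution should stop after one chloride because the aryloxy group makes 17 a poorer electrophile than 15, and O-attack of the phenol outruns C-acylation at low temperature.

Step 11
Reactants: 17 3-chloro-4-(3,5-dimethoxyphenoxy)cyclobut-3-ene-1,2-dione; 13 1-bromo-6-(3,5-dimethoxyphenoxy)-3,7,9-trimethoxydibenzo[b,d]furan-2-ol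
Product: 18 3-{[1-bromo-6-(3,5-dimethoxyphenoxy)-3,7,9-trimethoxydibenzo[b,d]furan-2-yl]oxy}-4-(3,5-dimethoxyphenoxy)cyclobut-3-ene-1,2-dione
Conditions: i-Pr2NEt, CH2Cl2, 0 °C → rt (13 as limiting reagent)
Reagents that add atoms: none
Why: Second addition–elimination (vinylogous acyl substitution) at the remaining C–Cl carbon: the hindrance of the di-ortho-substituted phenol matters little at this flat, strongly electrophilic carbon, and a hindered amine base without excess phenoxide limits exchange of the aryloxy groups.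

Step 12
Reactants: 18 mixed bis(aryloxy)cyclobutenedione; 19 methyl vinyl ether
Product: 21 rac-3-{[1-bromo-6-(3,5-dimethoxyphenoxy)-3,7,9-trimethoxydibenzo[b,d]furan-2-yl]oxy}-2-(3,5-dimethoxyphenoxy)-4-hydroxy-4-(1-methoxyethenyl)cyclobut-2-en-1-one, via 1-methoxyvinyllithium 20 (not isolated)
Conditions: 19 (excess), t-BuLi, THF, −78 → 0 °C; then added to 18 (1.05 equiv of 20), THF, −78 °C; aq NH4Cl, −78 °C
Reagents that add atoms: none
Why: 1,2-Addition of an alkenyllithium to a cyclobutenedione carbonyl: the ring C aryloxy group is twisted out of conjugation with its own ring by its two ortho substituents and is the better donor, so it deactivates the carbonyl next to the ring A aryloxy carbon and attack is expected at the carbonyl next to the ring C aryloxy carbon; the new carbinol centre forms as a racemate and is erased in step 13.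

Step 13
Reactants: 21 rac-4-hydroxy-4-(1-methoxyethenyl)-2,3-bis(aryloxy)cyclobutenone
Product: 24 3-{[1-bromo-6-(3,5-dimethoxyphenoxy)-3,7,9-trimethoxydibenzo[b,d]furan-2-yl]oxy}-2-(3,5-dimethoxyphenoxy)-5-methoxybenzene-1,4-diol, via dienylketene 22 (not isolated), via cyclohexadienone tautomer 23 (not isolated)
Conditions: PhMe (degassed), 110 °C, Ar; product kept under Ar
Reagents that add atoms: none
Why: Thermal conrotatory 4π-electrocyclic opening of the cyclobutenone C1–C4 bond gives dienylketene 22, and because the donor hydroxyl rotates outward the 1-methoxyvinyl group ends up cis to the ketene. Thermal disrotatory 6π electrocyclisation then joins the ketene carbon to the vinyl CH2 carbon (the only ring formed, a six-membered carbocycle), and tautomerisation of dienone 23 aromatises ring B with its two new hydroxyls para to each other. The closest known reaction type is the Moore ring expansion of squarate-derived 4-alkenyl-4-hydroxycyclobutenones, including 1-alkoxyalkenyl cases. No stereocentre is created, and the racemic carbinol centre of 21 is destroyed. The selectivity needed is torquoselectivity (hydroxyl outward; inward rotation would let the oxygen capture the ketene), and the strong outward preference of a π-donor at C4 secures it. The substitution pattern of ring B needs no further control because all six ring atoms and their substituents are already fixed in 21.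

Step 14
Reactants: 24 ring B hydroquinone
Product: 25 phlorofucofuroeckol A octamethyl ether with one free hydroxyl on ring B (ortho to the ring A ether)
Conditions: CuI (0.5 equiv), N,N-dimethylglycine·HCl, Cs2CO3, 1,4-dioxane (degassed), 100 °C, Ar
Reagents that add atoms: none
Why: Intramolecular Ullmann-type C–O coupling: only the hydroxyl flanked by the methoxy group and the ring C ether can reach the bay bromide through a six-membered closure, so the other hydroxyl should stay free, and closure relieves the bromine–methoxy strain across the bay.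

Step 15
Reactants: 25 octamethyl ether
Product: 26 phlorofucofuroeckol A
Conditions: BBr3 (excess), CH2Cl2, −78 °C → rt; MeOH, then H2O; Ar
Reagents that add atoms: none
Why: Lewis-acid ether cleavage (BBr3 demethylation): bromide attacks the methyl group of each boron-complexed aryl methyl ether, whereas the diaryl ether, dioxin and furan C–O bonds have no sp3 carbon to attack and should survive.

Compound list
1 | 5-bromovanillin | COc1cc(C=O)cc(Br)c1O | starting material
2 | 3-bromo-4-hydroxy-2-iodo-5-methoxybenzaldehyde | COc1cc(C=O)c(I)c(Br)c1O | intermediate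
3 | 4-(benzyloxy)-3-bromo-2-iodo-5-methoxybenzaldehyde | COc1cc(C=O)c(I)c(Br)c1OCc1ccccc1 | intermediate
4 | 4-(benzyloxy)-3-bromo-2-iodo-5-methoxyphenyl formate | COc1cc(OC=O)c(I)c(Br)c1OCc1ccccc1 | intermediate
5 | 4-(benzyloxy)-3-bromo-2-iodo-5-methoxyphenol | COc1cc(O)c(I)c(Br)c1OCc1ccccc1 | intermediate
6 | 2-fluoro-4,6-dimethoxybenzaldehyde | COc1cc(F)c(C=O)c(OC)c1 | starting material
7 | 2-[4-(benzyloxy)-3-bromo-2-iodo-5-methoxyphenoxy]-4,6-dimethoxybenzaldehyde | COc1cc(Oc2cc(OC)cc(OC)c2C=O)c(I)c(Br)c1OCc1ccccc1 | intermediate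
8 | 8-(benzyloxy)-9-bromo-1,3,7-trimethoxydibenzo[b,d]furan-4-carbaldehyde | COc1cc2oc3c(C=O)c(OC)cc(OC)c3c2c(Br)c1OCc1ccccc1 | intermediate
9 | 8-(benzyloxy)-9-bromo-1,3,7-trimethoxydibenzo[b,d]furan-4-yl formate | COc1cc2oc3c(OC=O)c(OC)cc(OC)c3c2c(Br)c1OCc1ccccc1 | intermediate
10 | 8-(benzyloxy)-9-bromo-1,3,7-trimethoxydibenzo[b,d]furan-4-ol | COc1cc2oc3c(O)c(OC)cc(OC)c3c2c(Br)c1OCc1ccccc1 | intermediate
11 | (3,5-dimethoxyphenyl)boronic acid | COc1cc(OC)cc(B(O)O)c1 | starting material
12 | 2-(benzyloxy)-1-bromo-6-(3,5-dimethoxyphenoxy)-3,7,9-trimethoxydibenzo[b,d]furan | COc1cc2oc3c(Oc4cc(OC)cc(OC)c4)c(OC)cc(OC)c3c2c(Br)c1OCc1ccccc1 | intermediate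
13 | 1-bromo-6-(3,5-dimethoxyphenoxy)-3,7,9-trimethoxydibenzo[b,d]furan-2-ol | Oc1c(OC)cc2oc3c(Oc4cc(OC)cc(OC)c4)c(OC)cc(OC)c3c2c1Br | intermediate
14 | squaric acid | OC1=C(O)C(=O)C1=O | starting material
15 | 3,4-dichlorocyclobut-3-ene-1,2-dione | ClC1=C(Cl)C(=O)C1=O | intermediate
16 | 3,5-dimethoxyphenol | COc1cc(O)cc(OC)c1 | starting material
17 | 3-chloro-4-(3,5-dimethoxyphenoxy)cyclobut-3-ene-1,2-dione | COc1cc(OC)cc(OC2=C(Cl)C(=O)C2=O)c1 | intermediate
18 | 3-{[1-bromo-6-(3,5-dimethoxyphenoxy)-3,7,9-trimethoxydibenzo[b,d]furan-2-yl]oxy}-4-(3,5-dimethoxyphenoxy)cyclobut-3-ene-1,2-dione | COc1cc(OC)cc(OC2=C(Oc3c(OC)cc4oc5c(Oc6cc(OC)cc(OC)c6)c(OC)cc(OC)c5c4c3Br)C(=O)C2=O)c1 | intermediate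
19 | methyl vinyl ether | C=COC | starting material
20 | 1-methoxyvinyllithium | [Li]C(=C)OC | intermediate
21 | rac-3-{[1-bromo-6-(3,5-dimethoxyphenoxy)-3,7,9-trimethoxydibenzo[b,d]furan-2-yl]oxy}-2-(3,5-dimethoxyphenoxy)-4-hydroxy-4-(1-methoxyethenyl)cyclobut-2-en-1-one (racemic, one enantiomer drawn) | C=C(OC)[C@]1(O)C(Oc2c(OC)cc3oc4c(Oc5cc(OC)cc(OC)c5)c(OC)cc(OC)c4c3c2Br)=C(Oc2cc(OC)cc(OC)c2)C1=O | intermediate
22 | (3Z)-3-{[1-bromo-6-(3,5-dimethoxyphenoxy)-3,7,9-trimethoxydibenzo[b,d]furan-2-yl]oxy}-2-(3,5-dimethoxyphenoxy)-4-hydroxy-5-methoxyhexa-1,3,5-trien-1-one (dienylketene, ketene carbon and methoxyvinyl group cis) | O=C=C(Oc1cc(OC)cc(OC)c1)/C(Oc1c(OC)cc2oc3c(Oc4cc(OC)cc(OC)c4)c(OC)cc(OC)c3c2c1Br)=C(\C(=C)OC)O | intermediate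
23 | 3-{[1-bromo-6-(3,5-dimethoxyphenoxy)-3,7,9-trimethoxydibenzo[b,d]furan-2-yl]oxy}-2-(3,5-dimethoxyphenoxy)-4-hydroxy-5-methoxycyclohexa-2,4-dien-1-one | O=C1CC(OC)=C(O)C(Oc2c(OC)cc3oc4c(Oc5cc(OC)cc(OC)c5)c(OC)cc(OC)c4c3c2Br)=C1Oc1cc(OC)cc(OC)c1 | intermediate
24 | 3-{[1-bromo-6-(3,5-dimethoxyphenoxy)-3,7,9-trimethoxydibenzo[b,d]furan-2-yl]oxy}-2-(3,5-dimethoxyphenoxy)-5-methoxybenzene-1,4-diol | COc1cc(O)c(Oc2cc(OC)cc(OC)c2)c(Oc2c(OC)cc3oc4c(Oc5cc(OC)cc(OC)c5)c(OC)cc(OC)c4c3c2Br)c1O | intermediate
25 | phlorofucofuroeckol A octamethyl ether, ring B hydroxyl ortho to the ring A ether free | COc1cc(OC)cc(Oc2c(O)cc(OC)c3c2Oc2c(OC)cc4oc5c(Oc6cc(OC)cc(OC)c6)c(OC)cc(OC)c5c4c2O3)c1 | intermediate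
26 | phlorofucofuroeckol A | Oc1cc(O)cc(Oc2c(O)cc(O)c3c2Oc2c(O)cc4oc5c(Oc6cc(O)cc(O)c6)c(O)cc(O)c5c4c2O3)c1 | target

Total step count: 15 steps.
Longest linear sequence: 13 steps (steps 1–8, then 11–15).

Steps most likely to fail

Step 12 (addition of 1-methoxyvinyllithium). What may go wrong is attack at the other carbonyl: steric shielding by the large ring C aryloxy group opposes the electronic bias, so site selectivity may be poor or inverted. Conjugate displacement of an aryloxide is a second possible failure. The fallback sets out from 18 and uses (Z)-2-methoxyvinyllithium (from (Z)-1-bromo-2-methoxyethene and t-BuLi, THF, −78 °C) in place of 20. Added to the same sterically preferred carbonyl, next to the ring A aryloxy carbon, it should give the regioisomeric carbinol rac-2-{[1-bromo-6-(3,5-dimethoxyphenoxy)-3,7,9-trimethoxydibenzo[b,d]furan-2-yl]oxy}-3-(3,5-dimethoxyphenoxy)-4-hydroxy-4-[(Z)-2-methoxyethenyl]cyclobut-2-en-1-one F1. Because the vinyl oxygen now sits on the terminal carbon, heating F1 in toluene (the same ring opening and 6π closure) should lead to the identical hydroquinone, so the fallback comes back to the route at 24.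

Step 13 (ring expansion). What may go wrong is loss of material before or during ring opening: cleavage of the α-hydroxy enol ether by traces of acid or base, capture of the ketene by the hydroxyl oxygen after inward rotation, or oxidation of the hydroquinone as it forms. The fallback sets out from 21 and silylates the tertiary hydroxyl (TESOTf, 2,6-lutidine, CH2Cl2, −78 °C) to give the triethylsilyl ether of 21 F2. Thermolysis of F2 (PhMe, 110 °C) follows the same electrocyclic course, known for 4-silyloxycyclobutenones, and should give the monosilylated hydroquinone F3, which carries the silyl group on the oxygen para to the free hydroxyl and cannot oxidise to a quinone. Desilylation (Bu4NF, AcOH, THF, 0 °C) returns to the route at 24.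

Step 14 (dioxin closure). What may go wrong is oxidative degradation of the electron-rich hydroquinone dianion under hot basic conditions before the hindered C–Br bond reacts. The fallback sets out from 24. The less hindered hydroxyl (between the ring CH and the ring A ether) is silylated selectively with TIPSCl and imidazole in DMF to give the mono-triisopropylsilyl ether F4. The ring is then closed by palladium-catalysed intramolecular C–O coupling (Pd(OAc)2, t-BuXPhos, K3PO4, PhMe, 100 °C), which should give the silyl-protected dioxin F5. Bu4NF in THF removes the silyl group and returns to the route at 25.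

Further compounds
F1 | step 12 | rac-2-{[1-bromo-6-(3,5-dimethoxyphenoxy)-3,7,9-trimethoxydibenzo[b,d]furan-2-yl]oxy}-3-(3,5-dimethoxyphenoxy)-4-hydroxy-4-[(Z)-2-methoxyethenyl]cyclobut-2-en-1-one (racemic, one enantiomer drawn) | CO/C=C\[C@]1(O)C(Oc2cc(OC)cc(OC)c2)=C(Oc2c(OC)cc3oc4c(Oc5cc(OC)cc(OC)c5)c(OC)cc(OC)c4c3c2Br)C1=O
F2 | step 13 | triethylsilyl ether of 21 (racemic, one enantiomer drawn) | C=C(OC)[C@]1(O[Si](CC)(CC)CC)C(Oc2c(OC)cc3oc4c(Oc5cc(OC)cc(OC)c5)c(OC)cc(OC)c4c3c2Br)=C(Oc2cc(OC)cc(OC)c2)C1=O
F3 | step 13 | 3-{[1-bromo-6-(3,5-dimethoxyphenoxy)-3,7,9-trimethoxydibenzo[b,d]furan-2-yl]oxy}-2-(3,5-dimethoxyphenoxy)-5-methoxy-4-[(triethylsilyl)oxy]phenol | COc1cc(O)c(Oc2cc(OC)cc(OC)c2)c(Oc2c(OC)cc3oc4c(Oc5cc(OC)cc(OC)c5)c(OC)cc(OC)c4c3c2Br)c1O[Si](CC)(CC)CC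
F4 | step 14 | 2-{[1-bromo-6-(3,5-dimethoxyphenoxy)-3,7,9-trimethoxydibenzo[b,d]furan-2-yl]oxy}-3-(3,5-dimethoxyphenoxy)-6-methoxy-4-[(triisopropylsilyl)oxy]phenol | COc1cc(O[Si](C(C)C)(C(C)C)C(C)C)c(Oc2cc(OC)cc(OC)c2)c(Oc2c(OC)cc3oc4c(Oc5cc(OC)cc(OC)c5)c(OC)cc(OC)c4c3c2Br)c1O
F5 | step 14 | triisopropylsilyl ether of 25 (silyl group on the ring B hydroxyl) | COc1cc(OC)cc(Oc2c(O[Si](C(C)C)(C(C)C)C(C)C)cc(OC)c3c2Oc2c(OC)cc4oc5c(Oc6cc(OC)cc(OC)c6)c(OC)cc(OC)c5c4c2O3)c1
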